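**Strategy.** The 14-membered ring is closed at C1–C14 (ring numbered from the side-chain-bearing methine C1 through the E-C4=C5 and Z-C8=C9 alkenes to C12, which carries CH2OH; C15=C16 is the exocyclic methylene). C1 is an allylic methine next to a 1,1-disubstituted alkene, the retron of an SN2′ substitution. The key step hydroborates the terminal C13=C14 vinyl group of an acyclic Z-allylic chloride (Cl on C16, alkene C1=C15) and, under a chiral copper catalyst, the alkylborane attacks C1 intramolecularly: one operation forms the ring, sets the C1 stereocentre and unveils the C15=C16 methylene by allylic transposition. The precursor is a linear C25 pentaene chloride assembled from neryl acetate.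

Key step: step 14

Remark: the absolute sense of induction of the CuOTf/DTBM-MeO-BIPHEP catalyst is to be established on the first run of step 8. In the common frame of a Z-allylic chloride the two copper steps need attack on opposite faces of the γ-carbon, so they should require opposite hands of the ligand.

**Step 1**
Reactants: 1 neryl acetate
Product: 2 (2Z,6E)-8-hydroxy-3,7-dimethylocta-2,6-dien-1-yl acetate
Conditions: SeO2 (cat.), t-BuOOH, salicylic acid (cat.), CH2Cl2, 25 °C
Reagents that add atoms: tert-butyl hydroperoxide, CC(C)(C)OO (oxygen passed on through catalytic selenium dioxide, O=[Se]=O)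
Why: SeO2 allylic oxidation (ene reaction, then [2,3]-shift) should attack only the terminal isopropylidene group, because the 2,3-alkene is deactivated by the allylic acetate, and its known E-selectivity hydroxylates the methyl trans to the chain.

**Step 2**
Reactants: 2 (2Z,6E)-8-hydroxy-3,7-dimethylocta-2,6-dien-1-yl acetate
Product: 3 (2Z,6E)-8-bromo-3,7-dimethylocta-2,6-dien-1-yl acetate
Conditions: CBr4, PPh3, CH2Cl2, 0 °C
Reagents that add atoms: carbon tetrabromide, BrC(Br)(Br)Br
Why: Appel bromination should convert the primary allylic alcohol into the bromide under neutral conditions without allylic transposition or loss of alkene geometry.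

**Step 3**
Reactants: 3 (2Z,6E)-8-bromo-3,7-dimethylocta-2,6-dien-1-yl acetate; 4 (1,3-dioxolan-2-ylmethyl)magnesium bromide
Product: 6 (2Z,6E)-9-(1,3-dioxolan-2-yl)-3,7-dimethylnona-2,6-dien-1-ol, via acetal acetate 5 (not isolated)
Conditions: 4 (2.5 equiv), Li2CuCl4 (cat.), THF, −78 → 0 °C; then K2CO3, MeOH, 25 °C
Reagents that add atoms: (1,3-dioxolan-2-ylmethyl)magnesium bromide (4), Br[Mg]CC1OCCO1
Why: Copper-catalysed Grignard coupling should substitute the primary allylic bromide at its unhindered α-carbon with the E geometry kept, and methanolysis in the same flask removes the acetate, so that any acetate already attacked by excess Grignard reagent also ends as 6.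

**Step 4**
Reactants: 6 (2Z,6E)-9-(1,3-dioxolan-2-yl)-3,7-dimethylnona-2,6-dien-1-ol
Product: 7 (2Z,6E)-9-(1,3-dioxolan-2-yl)-3,7-dimethylnona-2,6-dienal
Conditions: TEMPO (cat.), PhI(OAc)2, CH2Cl2, 25 °C
Reagents that add atoms: none
Why: Oxoammonium (TEMPO) oxidation should turn the Z-allylic alcohol into the Z-enal without Z/E isomerisation and without touching the acetal or the isolated alkene.

**Step 5**
Reactants: 7 (2Z,6E)-9-(1,3-dioxolan-2-yl)-3,7-dimethylnona-2,6-dienal
Product: 8 2-[(3E,7Z)-3,7-dimethyldeca-3,7,9-trien-1-yl]-1,3-dioxolane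
Conditions: Ph3PCH3Br, KN(SiMe3)2, THF, −78 → 0 °C
Reagents that add atoms: methyltriphenylphosphonium bromide, C[P+](c1ccccc1)(c1ccccc1)c1ccccc1.[Br-]
Why: Wittig methylenation at low temperature should give the terminal 1,3-diene while the Z geometry of the trisubstituted alkene is retained.

**Step 6**
Reactants: 9 (Z)-but-2-ene-1,4-diol
Product: 10 (Z)-4-[(tert-butyldiphenylsilyl)oxy]but-2-en-1-ol
Conditions: NaH (1 equiv), THF, 0 °C; then t-BuPh2SiCl
Reagents that add atoms: tert-butyl(chloro)diphenylsilane, CC(C)(C)[Si](Cl)(c1ccccc1)c1ccccc1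
Why: Silylation of the sparingly soluble monosodium alkoxide of the symmetric diol should stop at the mono-ether.

**Step 7**
Reactants: 10 (Z)-4-[(tert-butyldiphenylsilyl)oxy]but-2-en-1-ol
Product: 11 tert-butyl{[(Z)-4-chlorobut-2-en-1-yl]oxy}diphenylsilane
Conditions: N-chlorosuccinimide, Me2S, CH2Cl2, −20 → 0 °C
Reagents that add atoms: N-chlorosuccinimide, O=C1CCC(=O)N1Cl
Why: Corey–Kim chlorination should give the primary allylic chloride by SN2 displacement of the alkoxysulfonium group without allylic shift or Z/E isomerisation.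

**Step 8**
Reactants: 8 2-[(3E,7Z)-3,7-dimethyldeca-3,7,9-trien-1-yl]-1,3-dioxolane; 11 tert-butyl{[(Z)-4-chlorobut-2-en-1-yl]oxy}diphenylsilane
Product: 13 tert-butyl{[(2S,5Z,9E)-12-(1,3-dioxolan-2-yl)-2-ethenyl-6,10-dimethyldodeca-5,9-dien-1-yl]oxy}diphenylsilane, via alkylborane 12 (not isolated)
Conditions: 9-BBN dimer, THF, 0 → 25 °C; then 11, CuOTf·(toluene)0.5 (cat.), DTBM-MeO-BIPHEP (cat.) of the handedness that delivers (S)-13, KOEt, 1,4-dioxane, 15 °C
Reagents that add atoms: tert-butyl{[(Z)-4-chlorobut-2-en-1-yl]oxy}diphenylsilane (11), ClC/C=C\CO[Si](C(C)(C)C)(c1ccccc1)c1ccccc1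
Why: 9-BBN should add only to the terminal CH2 of the diene, and the derived borate passes its primary alkyl group to copper for the known enantioselective γ-selective (SN2′) allyl–alkyl coupling with a Z-allylic chloride, in which the chiral bisphosphine sets C12 by delivery to the si face of the γ-carbon.

**Step 9**
Reactants: 13 tert-butyl{[(2S,5Z,9E)-12-(1,3-dioxolan-2-yl)-2-ethenyl-6,10-dimethyldodeca-5,9-dien-1-yl]oxy}diphenylsilane
Product: 14 (4E,8Z,12S)-12-{[(tert-butyldiphenylsilyl)oxy]methyl}-4,8-dimethyltetradeca-4,8,13-trienal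
Conditions: 2 M HCl aq, THF, 25 °C
Reagents that add atoms: water, O
Why: Dilute aqueous acid should hydrolyse the dioxolane to the aldehyde while the silyl ether and the alkenes stay intact.

**Step 10**
Reactants: 15 methyl 2-[bis(2,2,2-trifluoroethoxy)phosphoryl]acetate; 16 5-bromo-2-methylpent-2-ene
Product: 17 methyl 2-[bis(2,2,2-trifluoroethoxy)phosphoryl]-6-methylhept-5-enoate (racemic)
Conditions: NaH, NaI (cat.), DMF, 0 → 50 °C
Reagents that add atoms: 5-bromo-2-methylpent-2-ene (16), CC(C)=CCCBr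
Why: C-alkylation of the stabilised phosphonoacetate anion with the primary bromide (iodide catalysis) should give the α-substituted olefination reagent.

**Step 11**
Reactants: 14 (4E,8Z,12S)-12-{[(tert-butyldiphenylsilyl)oxy]methyl}-4,8-dimethyltetradeca-4,8,13-trienal; 17 methyl 2-[bis(2,2,2-trifluoroethoxy)phosphoryl]-6-methylhept-5-enoate
Product: 18 methyl (2Z,6E,10Z,14S)-14-{[(tert-butyldiphenylsilyl)oxy]methyl}-6,10-dimethyl-2-(4-methylpent-3-en-1-yl)hexadeca-2,6,10,15-tetraenoate
Conditions: KN(SiMe3)2, 18-crown-6, THF, −78 °C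
Reagents that add atoms: methyl 2-[bis(2,2,2-trifluoroethoxy)phosphoryl]-6-methylhept-5-enoate (17), COC(=O)C(CCC=C(C)C)P(=O)(OCC(F)(F)F)OCC(F)(F)F
Why: Still–Gennari olefination with the electron-poor phosphonate and a dissociated potassium base should be kinetically controlled and place the ester cis to the aldehyde-derived chain (Z-enoate).

**Step 12**
Reactants: 18 methyl (2Z,6E,10Z,14S)-14-{[(tert-butyldiphenylsilyl)oxy]methyl}-6,10-dimethyl-2-(4-methylpent-3-en-1-yl)hexadeca-2,6,10,15-tetraenoate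
Product: 19 (2Z,6E,10Z,14S)-14-{[(tert-butyldiphenylsilyl)oxy]methyl}-6,10-dimethyl-2-(4-methylpent-3-en-1-yl)hexadeca-2,6,10,15-tetraen-1-ol
Conditions: i-Bu2AlH, CH2Cl2, −78 °C
Reagents that add atoms: none
Why: 1,2-Reduction of the enoate by the aluminium hydride should give the Z-allylic alcohol with the alkene geometry and the silyl ether unchanged.

**Step 13**
Reactants: 19 (2Z,6E,10Z,14S)-14-{[(tert-butyldiphenylsilyl)oxy]methyl}-6,10-dimethyl-2-(4-methylpent-3-en-1-yl)hexadeca-2,6,10,15-tetraen-1-ol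
Product: 20 tert-butyl{[(2S,5Z,9E,13Z)-14-(chloromethyl)-2-ethenyl-6,10,18-trimethylnonadeca-5,9,13,17-tetraen-1-yl]oxy}diphenylsilane
Conditions: N-chlorosuccinimide, Me2S, CH2Cl2, −20 → 0 °C
Reagents that add atoms: N-chlorosuccinimide, O=C1CCC(=O)N1Cl
Why: Corey–Kim chlorination should convert the primary allylic alcohol into the chloride by SN2 displacement without allylic transposition, as it does for terpenoid allylic alcohols.

**Step 14**
Reactants: 20 tert-butyl{[(2S,5Z,9E,13Z)-14-(chloromethyl)-2-ethenyl-6,10,18-trimethylnonadeca-5,9,13,17-tetraen-1-yl]oxy}diphenylsilane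
Product: 22 tert-butyl{[(1S,4Z,8E,12S)-5,9-dimethyl-12-(6-methylhepta-1,5-dien-2-yl)cyclotetradeca-4,8-dien-1-yl]methoxy}diphenylsilane, via alkylborane 21 (not isolated)
Conditions: 9-BBN dimer, THF, 25 °C; KOEt, 0 °C; then slow addition (syringe pump) to CuOTf·(toluene)0.5 (cat.), DTBM-MeO-BIPHEP (cat.) of the handedness that gives (1S,12S)-22, 1,4-dioxane, 25–40 °C, final concentration about 2 mM
Reagents that add atoms: none
Why: Proposed new method: 9-BBN adds only to the monosubstituted C13=C14 alkene (boron on C14; the four trisubstituted alkenes are inert), ethoxide turns the borane into a borate that passes the C14 alkyl group to bisphosphine-bound monovalent copper, and the alkylcopper attacks C1 of the Z-allylic chloride anti to the leaving group (oxidative addition at the γ-carbon, then reductive elimination), so that chloride leaves from C16 and the C15=C16 methylene appears. The closest known reaction type is the copper-catalysed enantioselective γ-selective coupling of alkyl-9-BBN reagents with Z-allylic chlorides, known between two molecules and on β-unbranched chlorides but not as a ring closure; copper-catalysed SN2′ alkylation of β-substituted allylic chlorides with Grignard reagents and macrocyclisation of tethered alkyl-9-BBN units by B-alkyl Suzuki coupling support the two extensions made here. The 14-membered ring closes in the 14-exo-trig mode. The new C1 stereocentre is set by the chiral ligand, which must deliver C14 to the si face of C1 to give the S configuration; C12 is three bonds away and should bias the result little. The step needs γ- over α-attack (α-attack would close a 16-membered ring) and ring closure over oligomerisation: the Z geometry holds the C16–Cl bond perpendicular to the alkene plane through allylic 1,3-strain, which favours the SN2′ path, and slow addition at high dilution favours the ring.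

**Step 15**
Reactants: 22 tert-butyl{[(1S,4Z,8E,12S)-5,9-dimethyl-12-(6-methylhepta-1,5-dien-2-yl)cyclotetradeca-4,8-dien-1-yl]methoxy}diphenylsilane
Product: 23 [(1S,4Z,8E,12S)-5,9-dimethyl-12-(6-methylhepta-1,5-dien-2-yl)cyclotetradeca-4,8-dien-1-yl]methanol
Conditions: Bu4NF, THF, 25 °C
Reagents that add atoms: none
Why: Fluoride should cleave the primary silyl ether and leave the polyene and both stereocentres untouched.

**Compound list**

1 | neryl acetate, (2Z)-3,7-dimethylocta-2,6-dien-1-yl acetate | CC(=O)OC/C=C(C)\CCC=C(C)C | starting material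
2 | (2Z,6E)-8-hydroxy-3,7-dimethylocta-2,6-dien-1-yl acetate | CC(=O)OC/C=C(C)\CC/C=C(C)/CO | intermediate
3 | (2Z,6E)-8-bromo-3,7-dimethylocta-2,6-dien-1-yl acetate | CC(=O)OC/C=C(C)\CC/C=C(C)/CBr | intermediate
4 | (1,3-dioxolan-2-ylmethyl)magnesium bromide (THF solution) | Br[Mg]CC1OCCO1 | starting material
5 | (2Z,6E)-9-(1,3-dioxolan-2-yl)-3,7-dimethylnona-2,6-dien-1-yl acetate | CC(=O)OC/C=C(C)\CC/C=C(C)/CCC1OCCO1 | intermediate (not isolated)
6 | (2Z,6E)-9-(1,3-dioxolan-2-yl)-3,7-dimethylnona-2,6-dien-1-ol | OC/C=C(C)\CC/C=C(C)/CCC1OCCO1 | intermediate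
7 | (2Z,6E)-9-(1,3-dioxolan-2-yl)-3,7-dimethylnona-2,6-dienal | O=C/C=C(C)\CC/C=C(C)/CCC1OCCO1 | intermediate
8 | 2-[(3E,7Z)-3,7-dimethyldeca-3,7,9-trien-1-yl]-1,3-dioxolane | C=C/C=C(C)\CC/C=C(C)/CCC1OCCO1 | intermediate
9 | (Z)-but-2-ene-1,4-diol | OC/C=C\CO | starting material
10 | (Z)-4-[(tert-butyldiphenylsilyl)oxy]but-2-en-1-ol | OC/C=C\CO[Si](C(C)(C)C)(c1ccccc1)c1ccccc1 | intermediate
11 | tert-butyl{[(Z)-4-chlorobut-2-en-1-yl]oxy}diphenylsilane | ClC/C=C\CO[Si](C(C)(C)C)(c1ccccc1)c1ccccc1 | intermediate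
12 | 9-[(3Z,7E)-10-(1,3-dioxolan-2-yl)-4,8-dimethyldeca-3,7-dien-1-yl]-9-borabicyclo[3.3.1]nonane | C1CC2CCCC(C1)B2CC/C=C(C)\CC/C=C(C)/CCC1OCCO1 | intermediate (not isolated)
13 | tert-butyl{[(2S,5Z,9E)-12-(1,3-dioxolan-2-yl)-2-ethenyl-6,10-dimethyldodeca-5,9-dien-1-yl]oxy}diphenylsilane | C=C[C@@H](CO[Si](C(C)(C)C)(c1ccccc1)c1ccccc1)CC/C=C(C)\CC/C=C(C)/CCC1OCCO1 | intermediate
14 | (4E,8Z,12S)-12-{[(tert-butyldiphenylsilyl)oxy]methyl}-4,8-dimethyltetradeca-4,8,13-trienal | C=C[C@@H](CO[Si](C(C)(C)C)(c1ccccc1)c1ccccc1)CC/C=C(C)\CC/C=C(C)/CCC=O | intermediate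
15 | methyl 2-[bis(2,2,2-trifluoroethoxy)phosphoryl]acetate | COC(=O)CP(=O)(OCC(F)(F)F)OCC(F)(F)F | starting material
16 | 5-bromo-2-methylpent-2-ene | CC(C)=CCCBr | starting material
17 | methyl 2-[bis(2,2,2-trifluoroethoxy)phosphoryl]-6-methylhept-5-enoate (racemic) | COC(=O)C(CCC=C(C)C)P(=O)(OCC(F)(F)F)OCC(F)(F)F | intermediate
18 | methyl (2Z,6E,10Z,14S)-14-{[(tert-butyldiphenylsilyl)oxy]methyl}-6,10-dimethyl-2-(4-methylpent-3-en-1-yl)hexadeca-2,6,10,15-tetraenoate | C=C[C@@H](CO[Si](C(C)(C)C)(c1ccccc1)c1ccccc1)CC/C=C(C)\CC/C=C(C)/CC/C=C(/CCC=C(C)C)C(=O)OC | intermediate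
19 | (2Z,6E,10Z,14S)-14-{[(tert-butyldiphenylsilyl)oxy]methyl}-6,10-dimethyl-2-(4-methylpent-3-en-1-yl)hexadeca-2,6,10,15-tetraen-1-ol | C=C[C@@H](CO[Si](C(C)(C)C)(c1ccccc1)c1ccccc1)CC/C=C(C)\CC/C=C(C)/CC/C=C(/CCC=C(C)C)CO | intermediate
20 | tert-butyl{[(2S,5Z,9E,13Z)-14-(chloromethyl)-2-ethenyl-6,10,18-trimethylnonadeca-5,9,13,17-tetraen-1-yl]oxy}diphenylsilane | C=C[C@@H](CO[Si](C(C)(C)C)(c1ccccc1)c1ccccc1)CC/C=C(C)\CC/C=C(C)/CC/C=C(/CCC=C(C)C)CCl | intermediate
21 | 9-BBN adduct of 20 (boron on the former terminal vinyl carbon), 9-[(3R,6Z,10E,14Z)-3-{[(tert-butyldiphenylsilyl)oxy]methyl}-15-(chloromethyl)-7,11,19-trimethylicosa-6,10,14,18-tetraen-1-yl]-9-borabicyclo[3.3.1]nonane | C1CC2CCCC(C1)B2CC[C@@H](CO[Si](C(C)(C)C)(c1ccccc1)c1ccccc1)CC/C=C(C)\CC/C=C(C)/CC/C=C(/CCC=C(C)C)CCl | intermediate (not isolated)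
22 | tert-butyl{[(1S,4Z,8E,12S)-5,9-dimethyl-12-(6-methylhepta-1,5-dien-2-yl)cyclotetradeca-4,8-dien-1-yl]methoxy}diphenylsilane | C=C(CCC=C(C)C)[C@@H]1CC/C(C)=C/CC/C(C)=C\CC[C@H](CO[Si](C(C)(C)C)(c2ccccc2)c2ccccc2)CC1 | intermediate
23 | [(1S,4Z,8E,12S)-5,9-dimethyl-12-(6-methylhepta-1,5-dien-2-yl)cyclotetradeca-4,8-dien-1-yl]methanol (CNP0262734.1) | C=C(CCC=C(C)C)[C@@H]1CC/C(C)=C/CC/C(C)=C\CC[C@H](CO)CC1 | target

**Step count.** Total: 15 steps. Longest linear sequence: 12 steps (steps 1–5, 8, 9, 11–15).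

**Steps most likely to fail**

1. Step 14 (Proposed new method). The alkylcopper may couple between molecules faster than it reaches its own allylic chloride (oligomerisation), attack at the α-carbon C16 may close a 16-membered ring, or ligand control of the C1 face may be eroded by the resident C12 centre. The fallback uses known chemistry, sets out from 20 and comes back at 22. Hydroboration of the vinyl group of 20 with 9-BBN and oxidation with NaBO3·4H2O should give the primary alcohol (3S,6Z,10E,14Z)-3-{[(tert-butyldiphenylsilyl)oxy]methyl}-15-(chloromethyl)-7,11,19-trimethylicosa-6,10,14,18-tetraen-1-ol F1, and Dess–Martin oxidation the corresponding aldehyde, the icosa-6,10,14,18-tetraenal F2. Under Nozaki–Hiyama–Kishi conditions (CrCl2, NaI, a chiral sulfonamide–oxazoline ligand, Et3N, THF, high dilution) the allylic chloride becomes an allylchromium reagent that adds through its γ-carbon C1 to the C14 aldehyde, an established way to close 14-membered terpenoid rings. This should give the anti homoallylic alcohol (1R,2S,5E,9Z,13S)-13-{[(tert-butyldiphenylsilyl)oxy]methyl}-5,9-dimethyl-2-(6-methylhepta-1,5-dien-2-yl)cyclotetradeca-5,9-dien-1-ol F3. The ligand hand is chosen for the required C1 configuration, and the carbinol centre is removed next. 1,1′-Thiocarbonyldiimidazole converts F3 into its O-cyclotetradecadienyl 1H-imidazole-1-carbothioate F4. Barton–McCombie reduction (Bu3SnH, AIBN, toluene, 80 °C, high tin hydride concentration to outrun 1,2-vinyl migration of the homoallyl radical) then gives 22.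

2. Step 8. Facial discrimination at C12 may be incomplete with this oxygenated allylic chloride, or α-substitution may compete and give the linear Z-alkene. The fallback replaces catalyst control by auxiliary control, sets out from 8 and comes back at 13. Hydroboration of 8 (9-BBN) with NaOH/H2O2 work-up should give (3Z,7E)-10-(1,3-dioxolan-2-yl)-4,8-dimethyldeca-3,7-dien-1-ol F5. Tf2O and 2,6-di-tert-butylpyridine in CH2Cl2 at −78 °C give its trifluoromethanesulfonate F6, which is used at once. The sodium dienolate of (S)-4-benzyl-3-[(E)-but-2-enoyl]-1,3-oxazolidin-2-one (NaN(SiMe3)2, THF, −78 °C) is alkylated at its α-carbon from the face opposite to the benzyl group (deconjugative alkylation of the oxazolidinone imide). This should give (4S)-4-benzyl-3-[(2S,5Z,9E)-12-(1,3-dioxolan-2-yl)-2-ethenyl-6,10-dimethyldodeca-5,9-dienoyl]-1,3-oxazolidin-2-one F7. LiBH4 (MeOH, THF, 0 °C) releases the auxiliary and gives (2S,5Z,9E)-12-(1,3-dioxolan-2-yl)-2-ethenyl-6,10-dimethyldodeca-5,9-dien-1-ol F8. Silylation (t-BuPh2SiCl, imidazole, DMF) gives 13.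

3. Step 3. The organocopper may attack the γ-carbon of the allylic bromide and give the branched 1,1-disubstituted alkene, or the β-alkoxy Grignard reagent may be lost by elimination before it couples. The fallback builds the same C–C bond by a sigmatropic rearrangement, sets out from 1 and comes back at 6. mCPBA (CH2Cl2, 0 °C) should epoxidise only the 6,7-alkene of 1 to give (Z)-5-(3,3-dimethyloxiran-2-yl)-3-methylpent-2-en-1-yl acetate F9. HIO4 (THF/H2O) cleaves it to (Z)-3-methyl-6-oxohex-2-en-1-yl acetate F10. CH2=C(CH3)MgBr at −78 °C adds to the aldehyde in preference to the acetate and gives (Z)-6-hydroxy-3,7-dimethylocta-2,7-dien-1-yl acetate F11. Exchange with ethyl vinyl ether (Hg(OAc)2 cat.) gives (Z)-6-(ethenyloxy)-3,7-dimethylocta-2,7-dien-1-yl acetate F12. Its Claisen rearrangement on heating (chair transition state, carbinol substituent equatorial) should give the E-configured (2Z,6E)-3,7-dimethyl-10-oxodeca-2,6-dien-1-yl acetate F13. Acetalisation (ethylene glycol, pyridinium p-toluenesulfonate, toluene, reflux) gives 5, and K2CO3/MeOH gives 6.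

**Further compounds**

F1 | step 14 | (3S,6Z,10E,14Z)-3-{[(tert-butyldiphenylsilyl)oxy]methyl}-15-(chloromethyl)-7,11,19-trimethylicosa-6,10,14,18-tetraen-1-ol | OCC[C@@H](CO[Si](C(C)(C)C)(c1ccccc1)c1ccccc1)CC/C=C(C)\CC/C=C(C)/CC/C=C(/CCC=C(C)C)CCl
F2 | step 14 | (3S,6Z,10E,14Z)-3-{[(tert-butyldiphenylsilyl)oxy]methyl}-15-(chloromethyl)-7,11,19-trimethylicosa-6,10,14,18-tetraenal | O=CC[C@@H](CO[Si](C(C)(C)C)(c1ccccc1)c1ccccc1)CC/C=C(C)\CC/C=C(C)/CC/C=C(/CCC=C(C)C)CCl
F3 | step 14 | (1R,2S,5E,9Z,13S)-13-{[(tert-butyldiphenylsilyl)oxy]methyl}-5,9-dimethyl-2-(6-methylhepta-1,5-dien-2-yl)cyclotetradeca-5,9-dien-1-ol | C=C(CCC=C(C)C)[C@@H]1CC/C(C)=C/CC/C(C)=C\CC[C@H](CO[Si](C(C)(C)C)(c2ccccc2)c2ccccc2)C[C@H]1O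
F4 | step 14 | O-[(1R,2S,5E,9Z,13S)-13-{[(tert-butyldiphenylsilyl)oxy]methyl}-5,9-dimethyl-2-(6-methylhepta-1,5-dien-2-yl)cyclotetradeca-5,9-dien-1-yl] 1H-imidazole-1-carbothioate | C=C(CCC=C(C)C)[C@@H]1CC/C(C)=C/CC/C(C)=C\CC[C@H](CO[Si](C(C)(C)C)(c2ccccc2)c2ccccc2)C[C@H]1OC(=S)n2ccnc2
F5 | step 8 | (3Z,7E)-10-(1,3-dioxolan-2-yl)-4,8-dimethyldeca-3,7-dien-1-ol | OCC/C=C(C)\CC/C=C(C)/CCC1OCCO1
F6 | step 8 | (3Z,7E)-10-(1,3-dioxolan-2-yl)-4,8-dimethyldeca-3,7-dien-1-yl trifluoromethanesulfonate | FC(F)(F)S(=O)(=O)OCC/C=C(C)\CC/C=C(C)/CCC1OCCO1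
F7 | step 8 | (4S)-4-benzyl-3-[(2S,5Z,9E)-12-(1,3-dioxolan-2-yl)-2-ethenyl-6,10-dimethyldodeca-5,9-dienoyl]-1,3-oxazolidin-2-one | C=C[C@@H](C(=O)N1[C@@H](Cc2ccccc2)COC1=O)CC/C=C(C)\CC/C=C(C)/CCC1OCCO1
F8 | step 8 | (2S,5Z,9E)-12-(1,3-dioxolan-2-yl)-2-ethenyl-6,10-dimethyldodeca-5,9-dien-1-ol | C=C[C@@H](CO)CC/C=C(C)\CC/C=C(C)/CCC1OCCO1
F9 | step 3 | (Z)-5-(3,3-dimethyloxiran-2-yl)-3-methylpent-2-en-1-yl acetate (racemic) | CC(=O)OC/C=C(C)\CCC1OC1(C)C
F10 | step 3 | (Z)-3-methyl-6-oxohex-2-en-1-yl acetate | CC(=O)OC/C=C(C)\CCC=O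
F11 | step 3 | (Z)-6-hydroxy-3,7-dimethylocta-2,7-dien-1-yl acetate (racemic) | CC(=O)OC/C=C(C)\CCC(O)C(C)=C
F12 | step 3 | (Z)-6-(ethenyloxy)-3,7-dimethylocta-2,7-dien-1-yl acetate (racemic) | CC(=O)OC/C=C(C)\CCC(OC=C)C(C)=C
F13 | step 3 | (2Z,6E)-3,7-dimethyl-10-oxodeca-2,6-dien-1-yl acetate | CC(=O)OC/C=C(C)\CC/C=C(C)/CCC=O
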